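## Analysis of the target

Compound 27 is a sesquilignan made of three C6–C3 units. A cis-fused 3,7-dioxabicyclo[3.3.0]octane (furofuran) carries a syringyl ring (ring C, free 4-OH) on C7 and a guaiacyl ring (ring B) on C7'. The 4-oxygen of ring B is bonded to C8'' of a 1-arylpropane-1,3-diol chain (C7''–C8''–C9'') that ends in a second guaiacyl ring (ring A, free 4-OH). Here C7, C8, C9 are the benzylic CH, the bridgehead CH and the OCH2 of the ring C half, C7', C8', C9' the same atoms of the ring B half, and the ether bridges are C7–O–C9' and C7'–O–C9.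

There are six stereocentres in two clusters. The bicycle is 7R, 8S, 7'R, 8'S (both aryl groups exo, H8 and H8' cis, the mirror-image series of (+)-pinoresinol). The chain is 7''S, 8''S (threo, the pattern of a syn aldol). Ring B and an ether oxygen insulate the clusters from each other, so each needs its own control element.

The three benzylic C–O bonds (C7–O, C7'–O, C7''–OH) ionise in acid, which epimerises these centres, and they are open to hydrogenolysis. The two free phenols are easily oxidised, and the 4-hydroxybenzylic alcohol on ring A can collapse to a quinone methide.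

The synthesis is hard for three reasons. The furofuran is unsymmetrical, so dimerising one cinnamyl alcohol cannot make it cleanly. Three phenolic oxygens with three different fates must be told apart. C7 and C7' must end exo without later equilibration.

The strategy rests on the chain C9–C8–C8'–C9' with the C7 and C7' arms trans across C8–C8'. This is a 3,4-trans-disubstituted γ-butyrolactone (C9' as carbonyl, C9 as acetal carbon) flanked by two aryl-bearing carbons at the carbonyl oxidation level. It therefore maps onto a ring C aldehyde, a butenolide and a ring B aldehyde.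

## Retrosynthetic reasoning

**27 from 26.** The last operation only uncovers the two phenols; no skeletal bond is cut. Both are carried as allyl ethers in 26 because allyl groups leave under neutral palladium catalysis. Benzyl ethers would need hydrogenolysis, which competes with cleavage of the three benzylic C–O bonds, and acid-labile groups would ionise C7, C7' and C7''.

**26 from 25, and 25 from 22 and 23.** The side chain is cut at C7''–C8''. This is the one C–C bond whose formation can set both chain centres at once. The threo 1,3-diol 26 is the reduction product of the syn aldol 25, and 25 comes from the aryloxyacetyl imide 22 and the ring A aldehyde 23. Cutting C8''–O instead would mean a displacement at a hindered secondary carbon next to a benzylic centre. The forward reaction must set 7''S and 8''S without help from the distant furofuran; the (R)-oxazolidinone does this through its Z boron enolate.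

**22 from 18 and 21; 18 from 17.** The aryloxyacetyl unit is detached at its O–CH2 bond, giving phenol 18 and the bromoacetyl imide 21 (from 19). A primary, carbonyl-activated halide is the easiest electrophile for a valuable phenol. 18 requires that the ring B oxygen be freed while the ring C oxygen stays masked, hence a silyl ether on ring B (17) and an allyl ether on ring C.

**17 from 15 (through 16); 15 from 14, 13 and 12.** Both ether bonds C7–O and C7'–O are cut. Each carbon is benzylic and para to an oxygen donor, so each bond can form by capture of a benzylic cation by a hydroxymethyl group. This makes tetraol 15 the precursor and makes the configuration of its two carbinols irrelevant. The closure has to place both aryl groups exo; the cis ring fusion follows from the (8S,8'S) chain. 15 is the reduction product of ketone 14, 14 is the unmasked dithiane 13, and 13 is the hydride reduction product of the lactone acetal 12.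

**12 from 3, 7 and 9.** 12 is cut at C7–C8 and at C8'–C7'. C8 is the β-carbon and C8' the α-carbon of an unsaturated lactone. The first bond is therefore a conjugate addition of an acyl anion equivalent of the ring C aldehyde (dithiane 3), and the second an aldol addition of the resulting enolate to the ring B aldehyde 9. Butenolide 7 supplies C9–C8–C8'–C9' and a removable stereocentre on C9 that controls C8, which in turn controls C8'. A cut at C8–C8' would instead demand an enantioselective union of two different C6–C3 halves.

**3, 7, 9, 21 and 23 from commercial materials.** 3 comes from 1 through 2 (O-allylation, thioacetalisation). 7 comes from 5 and 6, with 5 made from 4 by photo-oxygenation; the acetal carbon of 7 epimerises, so one epimer can be collected by crystallisation. 9 and 23 are the silyl and allyl ethers of 8.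

## Alternatives that were turned down

**Alternative 1:** The ring B tetrahydrofuran is cut at C7'–O and C8–C9, which removes one formaldehyde unit (A3) and leads back to the aryl cyclopropane lactone A2. In A2 ring B is the donor, and the C7 lactone carbonyl and an extra ester on C8 are the acceptors. Forward, Sn(OTf)2 would polarise the C7'–C8 bond and A3 would add across it, oxygen to C7' with inversion and carbon to C8, giving the cis-fused tetrahydrofuran lactone A1.
- For: the C7' configuration is transferred stereospecifically from the cyclopropane, and the Lewis acid is catalytic. On this point it is stronger than the chosen route, which depends on kinetic control when the C7 and C7' cations close.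
- Against: A3 is the least manageable aldehyde for this cycloaddition because it oligomerises under the Lewis acid. The electron-rich silyloxyaryl donor favours a long-lived benzylic zwitterion, so stereospecificity at C7' may leak. A2 itself needs an enantioselective cyclopropanation.
- Against, decisive: A1 contains only ring B. The C8 ester must then be removed and ring C added to the C7 carbonyl, and reduction of the resulting lactol through its oxocarbenium ion delivers hydride from the convex face, which places ring C endo (the wrong C7 epimer).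
- Comparison: the chosen route brings in both rings and all four chain carbons in one step and treats C7 and C7' alike.

**Alternative 2:** Both C7–O and C7'–O are cut with both benzylic carbons reduced to CH2, which leads to the dibenzylbutanediol A5. Forward, DDQ would oxidise the CH2 para to the free ring B phenol to a quinone methide and the CH2 of the ring C benzyl ether to a cation, each captured by a hydroxymethyl group, to give furofuran A4.
- For: it is the shortest end game. There are no carbinols to make and no dithiane to unmask, ring B needs no protecting group, and A5 is available from related butenolide chemistry. In step count after the skeleton is assembled it beats the chosen route.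
- Against: the two benzylic sites are unequal. The ring B side reacts through its phenol, but the ring C side has no free phenol and needs hydride abstraction from a trialkoxyarene. That is slower than three competing processes: further oxidation of the newly formed, doubly activated C7'–H ether position, oxidation of the benzyl protecting group, and attack of an electron-rich ring on the neighbouring cation to give an aryltetralin.
- Comparison: the chosen route pays three redox steps (7 to 9) to hold C7 and C7' at the alcohol level from the start, so no oxidant has to choose among several electron-rich benzylic positions late on.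

**Alternative 3:** The C7–C8 bond is cut. Ring C arrives as a benzyl ether on the C9' oxygen and C8 as the diazo carbon of lactone A7. Forward, Rh2(OAc)4 would form the carbene at C8, which inserts into the C7–H bond (activated by the ether oxygen and the aryl ring), closing the ring C7–O–C9'–C8'–C8 and giving furofuranone A6.
- For: a C–C bond and a ring form in one catalytic step, cis fusion is enforced, and no stoichiometric auxiliary is used. In atom economy it is stronger than the chosen route.
- Against: the carbene has a hydrogen on the adjacent C8', and 1,2-hydride shift to the butenolide is a fast competing path. Cyclopropanation of ring C and insertion at other ether C–H bonds are further leaks. The exo or endo placement of ring C at C7 is decided by the insertion transition state with no reliable bias.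
- Against: A7 presupposes an asymmetric synthesis of the trans-4,5-disubstituted lactone plus a diazo transfer, and the C9 carbonyl of A6 must still be reduced to CH2 under Lewis-acidic conditions that endanger the benzylic ethers.
- Comparison: the chosen route takes its absolute configuration from a crystalline, recoverable auxiliary and forms the same bond by a polar addition with a predictable facial bias.

Key step: step 6

Remark: C7' (formed in step 6) and C7 (formed in step 9) are carbinol centres expected as epimer mixtures; C7' is written as the 7'R epimer, C7 is left undefined, and both are erased when the benzylic cations form in step 10.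

Remark: the ring A and ring C phenols are carried as allyl ethers so that no hydrogenolysis or acid is needed once the benzylic ethers exist.

## Route

**Step 1**
Reactants: 1 syringaldehyde
Product: 2 4-(allyloxy)-3,5-dimethoxybenzaldehyde
Conditions: CH2=CHCH2Br, K2CO3, DMF, 60 °C
Reagents that add atoms: allyl bromide, C=CCBr
Why: Williamson ether synthesis; the acidic, flanked phenol is deprotonated by K2CO3 and the unhindered allylic bromide is displaced readily.

**Step 2**
Reactants: 2 4-(allyloxy)-3,5-dimethoxybenzaldehyde
Product: 3 2-[4-(allyloxy)-3,5-dimethoxyphenyl]-1,3-dithiane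
Conditions: HS(CH2)3SH, BF3·OEt2 (cat.), CH2Cl2, 0 °C → rt
Reagents that add atoms: propane-1,3-dithiol, SCCCS
Why: Lewis-acid-catalysed dithioacetalisation of an aromatic aldehyde; the allyl ether and methyl ethers are inert to catalytic BF3·OEt2 at this temperature.

**Step 3**
Reactants: 4 furfural
Product: 5 5-hydroxyfuran-2(5H)-one (racemic)
Conditions: O2, hν (visible), rose bengal (cat.), MeOH, rt
Reagents that add atoms: oxygen, O=O
Why: Dye-sensitised singlet oxygen adds [4+2] across the furan; methanol opens the endoperoxide with loss of the formyl carbon as methyl formate (photo-oxygenation of furfural), leaving the γ-hydroxybutenolide.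

**Step 4**
Reactants: 5 5-hydroxyfuran-2(5H)-one, 6 (1S,2R,5S)-(+)-menthol
Product: 7 (5S)-5-{[(1S,2R,5S)-2-isopropyl-5-methylcyclohexyl]oxy}furan-2(5H)-one
Conditions: neat, 100 °C; crystallisation from petroleum ether, −20 °C; mother liquor re-equilibrated with TsOH (cat.) and recrystallised
Reagents that add atoms: none
Why: Acetalisation of the pseudo-acid gives both C5 epimers, which interconvert under acid. The (5S) acetal of (+)-menthol is the mirror image of the well-known crystalline (5R) acetal of (−)-menthol, so crystallisation with recycling should deliver 7 as one stereoisomer.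

**Step 5**
Reactants: 8 vanillin
Product: 9 4-(tert-butyldimethylsilyloxy)-3-methoxybenzaldehyde
Conditions: TBSCl, imidazole, DMF, rt
Reagents that add atoms: tert-butyldimethylsilyl chloride, CC(C)(C)[Si](C)(C)Cl
Why: Imidazole-promoted silylation of a phenol; the aryl silyl ether withstands enolates and hydride and is later removed by fluoride without touching allyl ethers.

**Step 6**
Reactants: 3 2-[4-(allyloxy)-3,5-dimethoxyphenyl]-1,3-dithiane, 7 (5S)-5-menthyloxyfuran-2(5H)-one, 9 4-(tert-butyldimethylsilyloxy)-3-methoxybenzaldehyde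
Product: 12 (3R,4S,5S)-4-{2-[4-(allyloxy)-3,5-dimethoxyphenyl]-1,3-dithian-2-yl}-3-{(R)-[4-(tert-butyldimethylsilyloxy)-3-methoxyphenyl](hydroxy)methyl}-5-{[(1S,2R,5S)-2-isopropyl-5-methylcyclohexyl]oxy}dihydrofuran-2(3H)-one (7'R epimer drawn; the 7'S epimer is expected alongside), via 2-lithio dithiane 10 (not isolated), via lithium lactone enolate 11 (not isolated)
Conditions: n-BuLi, THF, −78 → −40 °C; 7, −78 °C; 9, −78 °C; AcOH, −78 °C
Reagents that add atoms: none
Why: n-BuLi removes the acidic C2–H of 3 to give the sulfur-stabilised anion 10, a soft and bulky acyl anion equivalent that adds 1,4 to butenolide 7 at C4 (= C8) and not to the lactone carbonyl. The closest known reaction type is the tandem Michael addition of lithiated 2-aryl-1,3-dithianes to 5-alkoxyfuran-2(5H)-ones with trapping of the lactone enolate by an electrophile, a three-component coupling. The anion approaches the ring face opposite the menthyloxy group on the neighbouring acetal carbon C5, so C8 (4S) is controlled by the (5S) centre of the auxiliary. With no proton source present, the lithium enolate 11 persists and adds through C3 (= C8') to the non-enolisable aldehyde 9 on the face away from the quaternary dithianyl carbon, which gives the 3,4-trans lactone and sets C8' (3R). The carbinol C7' comes from a chair aldol transition state of a ring-locked E enolate, which gives little control and may favour the anti (7'S) epimer; this is harmless because C7' is ionised in step 10. No ring is closed; two skeletal bonds (C7–C8 and C8'–C7') and three stereocentres are formed. The step needs 1,4 over 1,2 selectivity, secured by the delocalised dithiane anion and the unhindered β-carbon, and anti then trans facial control, secured by the single acetal stereocentre and relayed by the bulky C8 substituent. Quenching with AcOH at −78 °C forestalls retro-aldol cleavage and β-elimination.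

**Step 7**
Reactants: 12 lactone acetal from step 6
Product: 13 (2S,3S)-2-{2-[4-(allyloxy)-3,5-dimethoxyphenyl]-1,3-dithian-2-yl}-3-{(R)-[4-(tert-butyldimethylsilyloxy)-3-methoxyphenyl](hydroxy)methyl}butane-1,4-diol
Conditions: LiAlH4, THF, 0 °C; Fieser work-up
Reagents that add atoms: none
Why: Hydride reduction of the lactone releases the C9 hemiacetal alkoxide, which collapses to the aldehyde with loss of menthoxide and is reduced in turn, so C9' and C9 both become CH2OH and menthol is recovered. At 0 °C the aryl silyl ether, the dithiane and the allyl ether are left alone, and the transient aldehydes are reduced faster than C8 or C8' can epimerise.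

**Step 8**
Reactants: 13 dithiane triol
Product: 14 (2S,3S)-1-[4-(allyloxy)-3,5-dimethoxyphenyl]-4-hydroxy-2-(hydroxymethyl)-3-{(R)-[4-(tert-butyldimethylsilyloxy)-3-methoxyphenyl](hydroxy)methyl}butan-1-one
Conditions: PhI(OCOCF3)2, NaHCO3, MeCN/H2O (9:1), 0 °C
Reagents that add atoms: water, O
Why: Oxidative dithiane hydrolysis: the trivalent iodine reagent activates sulfur, the aryl-stabilised thionium ion is captured by water (or first by the C9' hydroxyl) and the second C–S bond is cleaved likewise. The reagent is mercury-free, which spares the allyl ether, and the short, cold, buffered reaction limits enolisation at C8 and acid ionisation at C7'. 14 may rest partly as its five-membered hemiketal with the C9' hydroxyl, which does not matter.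

**Step 9**
Reactants: 14 keto triol (used directly)
Product: 15 (2S,3S)-2-{[4-(allyloxy)-3,5-dimethoxyphenyl](hydroxy)methyl}-3-{(R)-[4-(tert-butyldimethylsilyloxy)-3-methoxyphenyl](hydroxy)methyl}butane-1,4-diol (C7 epimers)
Conditions: NaBH4, MeOH, 0 °C
Reagents that add atoms: none
Why: Borohydride reduction of the aryl ketone, run at once so that the enolisable β-hydroxy ketone does not linger. The new C7 carbinol needs no control because it is ionised in the next step.

**Step 10**
Reactants: 15 tetraol
Product: 17 (1R,3aS,4R,6aS)-1-[4-(allyloxy)-3,5-dimethoxyphenyl]-4-[4-(tert-butyldimethylsilyloxy)-3-methoxyphenyl]tetrahydro-1H,3H-furo[3,4-c]furan, via monocyclic tetrahydrofuran diol 16 (not isolated)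
Conditions: CSA (0.1 equiv), 4 Å MS, CH2Cl2, 0 °C → rt
Reagents that add atoms: none
Why: Acid-catalysed double cyclodehydration: each benzylic carbinol ionises to an oxygen-stabilised benzylic cation and is captured by the hydroxymethyl group two carbons away (C9–OH at C7', C9'–OH at C7) in a five-membered closure. The (8S,8'S) chain can only give the cis-fused bicycle, and each aryl group should take the less hindered exo position trans to the adjacent ring bond. Catalytic acid, low temperature and sieves keep the closure kinetic so that the product is not re-ionised.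

**Step 11**
Reactants: 17 furofuran silyl ether
Product: 18 4-{(1R,3aS,4R,6aS)-4-[4-(allyloxy)-3,5-dimethoxyphenyl]tetrahydro-1H,3H-furo[3,4-c]furan-1-yl}-2-methoxyphenol
Conditions: Bu4NF, AcOH, THF, 0 °C
Reagents that add atoms: none
Why: Fluoride cleaves the aryl Si–O bond selectively; allyl ethers and the furofuran are inert, and the AcOH buffer keeps the medium near neutral.

**Step 12**
Reactants: 19 (R)-4-benzyloxazolidin-2-one
Product: 21 (R)-4-benzyl-3-(bromoacetyl)oxazolidin-2-one, via N-lithio oxazolidinone 20 (not isolated)
Conditions: n-BuLi, THF, −78 °C; BrCH2COBr, −78 °C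
Reagents that add atoms: bromoacetyl bromide, BrCC(=O)Br
Why: N-Acylation of the lithiated oxazolidinone by the acid bromide, which reacts at the acyl carbon much faster than at the CH2Br carbon at −78 °C.

**Step 13**
Reactants: 18 furofuran phenol, 21 (R)-4-benzyl-3-(bromoacetyl)oxazolidin-2-one
Product: 22 (R)-4-benzyl-3-[2-(4-{(1R,3aS,4R,6aS)-4-[4-(allyloxy)-3,5-dimethoxyphenyl]tetrahydro-1H,3H-furo[3,4-c]furan-1-yl}-2-methoxyphenoxy)acetyl]oxazolidin-2-one
Conditions: K2CO3, acetone, rt
Reagents that add atoms: none
Why: Williamson ether synthesis; displacement at the α-carbonyl bromide by the phenoxide is much faster than attack at the imide carbonyl, and 18 has no other acidic or nucleophilic site.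

**Step 14**
Reactants: 8 vanillin
Product: 23 4-(allyloxy)-3-methoxybenzaldehyde
Conditions: CH2=CHCH2Br, K2CO3, DMF, rt
Reagents that add atoms: allyl bromide, C=CCBr
Why: Williamson ether synthesis on the phenol, as in step 1.

**Step 15**
Reactants: 22 aryloxyacetyl imide, 23 4-(allyloxy)-3-methoxybenzaldehyde
Product: 25 (R)-4-benzyl-3-[(2R,3S)-3-[4-(allyloxy)-3-methoxyphenyl]-3-hydroxy-2-(4-{(1R,3aS,4R,6aS)-4-[4-(allyloxy)-3,5-dimethoxyphenyl]tetrahydro-1H,3H-furo[3,4-c]furan-1-yl}-2-methoxyphenoxy)propanoyl]oxazolidin-2-one, via Z dibutylboron enolate 24 (not isolated)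
Conditions: Bu2BOTf, iPr2NEt, CH2Cl2, −78 → 0 °C; 23, −78 → 0 °C; pH 7 buffer, MeOH, H2O2, 0 °C
Reagents that add atoms: none
Why: Evans syn aldol of a glycolate-type imide: soft enolisation gives the Z boron enolate 24, which reacts through a closed chair transition state with the dipole-opposed auxiliary shielding one face. The (R)-benzyl group sets 8'' (2R in the imide) and the chair sets 7''S syn to it, which is the threo pattern of the target. The amine-buffered boron triflate should leave the furofuran ethers alone, since they are no more labile than 4-methoxybenzyl ethers, which tolerate these conditions.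

**Step 16**
Reactants: 25 syn aldol imide
Product: 26 (1S,2S)-1-[4-(allyloxy)-3-methoxyphenyl]-2-(4-{(1R,3aS,4R,6aS)-4-[4-(allyloxy)-3,5-dimethoxyphenyl]tetrahydro-1H,3H-furo[3,4-c]furan-1-yl}-2-methoxyphenoxy)propane-1,3-diol
Conditions: NaBH4, THF/H2O, 0 °C → rt
Reagents that add atoms: none
Why: Reductive cleavage of the N-acyl oxazolidinone: hydride attacks the activated exocyclic carbonyl and reduces it to the primary alcohol (C9''), releasing 19 for reuse. Reduction is faster than enolisation, so C8'' keeps its configuration, and borohydride in wet THF does not touch the allyl groups.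

**Step 17**
Reactants: 26 bis(allyl ether)
Product: 27 (1S,2S)-1-(4-hydroxy-3-methoxyphenyl)-2-(4-{(1R,3aS,4R,6aS)-4-(4-hydroxy-3,5-dimethoxyphenyl)tetrahydro-1H,3H-furo[3,4-c]furan-1-yl}-2-methoxyphenoxy)propane-1,3-diol
Conditions: Pd(PPh3)4 (cat.), morpholine, THF, rt
Reagents that add atoms: none
Why: Zerovalent palladium ionises each aryl allyl ether to a π-allyl complex and a phenoxide, and morpholine captures the allyl group. No acid, strong base or hydrogen is present, so the benzylic C–O bonds at C7, C7' and C7'' are not at risk.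

## Compound list

1 | syringaldehyde | COc1cc(C=O)cc(OC)c1O | starting material
2 | 4-(allyloxy)-3,5-dimethoxybenzaldehyde | COc1cc(C=O)cc(OC)c1OCC=C | intermediate
3 | 2-[4-(allyloxy)-3,5-dimethoxyphenyl]-1,3-dithiane | COc1cc(C2SCCCS2)cc(OC)c1OCC=C | intermediate
4 | furfural | O=Cc1ccco1 | starting material
5 | 5-hydroxyfuran-2(5H)-one (racemic) | O=C1C=CC(O)O1 | intermediate
6 | (1S,2R,5S)-(+)-menthol | C[C@H]1CC[C@@H]([C@H](C1)O)C(C)C | starting material
7 | (5S)-5-{[(1S,2R,5S)-2-isopropyl-5-methylcyclohexyl]oxy}furan-2(5H)-one | O=C1C=C[C@@H](O[C@H]2C[C@@H](C)CC[C@@H]2C(C)C)O1 | intermediate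
8 | vanillin | COc1cc(C=O)ccc1O | starting material
9 | 4-(tert-butyldimethylsilyloxy)-3-methoxybenzaldehyde | COc1cc(C=O)ccc1O[Si](C)(C)C(C)(C)C | intermediate
10 | 2-lithio-2-[4-(allyloxy)-3,5-dimethoxyphenyl]-1,3-dithiane | [Li]C1(SCCCS1)c1cc(OC)c(OCC=C)c(OC)c1 | intermediate
11 | lithium (4S,5S)-4-{2-[4-(allyloxy)-3,5-dimethoxyphenyl]-1,3-dithian-2-yl}-5-(menthyloxy)-4,5-dihydrofuran-2-olate | [Li]OC1=C[C@H](C2(SCCCS2)c2cc(OC)c(OCC=C)c(OC)c2)[C@@H](O[C@H]2C[C@@H](C)CC[C@@H]2C(C)C)O1 | intermediate
12 | (3R,4S,5S)-4-{2-[4-(allyloxy)-3,5-dimethoxyphenyl]-1,3-dithian-2-yl}-3-{(R)-[4-(tert-butyldimethylsilyloxy)-3-methoxyphenyl](hydroxy)methyl}-5-(menthyloxy)dihydrofuran-2(3H)-one | O1[C@H](O[C@H]2C[C@@H](C)CC[C@@H]2C(C)C)[C@@H](C2(SCCCS2)c2cc(OC)c(OCC=C)c(OC)c2)[C@H]([C@@H](O)c2ccc(O[Si](C)(C)C(C)(C)C)c(OC)c2)C1=O | intermediate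
13 | (2S,3S)-2-{2-[4-(allyloxy)-3,5-dimethoxyphenyl]-1,3-dithian-2-yl}-3-{(R)-[4-(tert-butyldimethylsilyloxy)-3-methoxyphenyl](hydroxy)methyl}butane-1,4-diol | OC[C@@H](C1(SCCCS1)c1cc(OC)c(OCC=C)c(OC)c1)[C@H]([C@@H](O)c1ccc(O[Si](C)(C)C(C)(C)C)c(OC)c1)CO | intermediate
14 | (2S,3S)-1-[4-(allyloxy)-3,5-dimethoxyphenyl]-4-hydroxy-2-(hydroxymethyl)-3-{(R)-[4-(tert-butyldimethylsilyloxy)-3-methoxyphenyl](hydroxy)methyl}butan-1-one | OC[C@@H](C(=O)c1cc(OC)c(OCC=C)c(OC)c1)[C@H]([C@@H](O)c1ccc(O[Si](C)(C)C(C)(C)C)c(OC)c1)CO | intermediate
15 | (2S,3S)-2-{[4-(allyloxy)-3,5-dimethoxyphenyl](hydroxy)methyl}-3-{(R)-[4-(tert-butyldimethylsilyloxy)-3-methoxyphenyl](hydroxy)methyl}butane-1,4-diol (C7 epimers) | OC[C@@H](C(O)c1cc(OC)c(OCC=C)c(OC)c1)[C@H]([C@@H](O)c1ccc(O[Si](C)(C)C(C)(C)C)c(OC)c1)CO | intermediate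
16 | [(2R,3S,4S)-4-{[4-(allyloxy)-3,5-dimethoxyphenyl](hydroxy)methyl}-2-[4-(tert-butyldimethylsilyloxy)-3-methoxyphenyl]oxolan-3-yl]methanol (C7 epimers) | COc1cc(ccc1O[Si](C)(C)C(C)(C)C)[C@@H]1OC[C@@H](C(O)c2cc(OC)c(OCC=C)c(OC)c2)[C@H]1CO | intermediate
17 | (1R,3aS,4R,6aS)-1-[4-(allyloxy)-3,5-dimethoxyphenyl]-4-[4-(tert-butyldimethylsilyloxy)-3-methoxyphenyl]tetrahydro-1H,3H-furo[3,4-c]furan | COc1cc(ccc1O[Si](C)(C)C(C)(C)C)[C@@H]1OC[C@@H]2[C@H]1CO[C@H]2c1cc(OC)c(OCC=C)c(OC)c1 | intermediate
18 | 4-{(1R,3aS,4R,6aS)-4-[4-(allyloxy)-3,5-dimethoxyphenyl]tetrahydro-1H,3H-furo[3,4-c]furan-1-yl}-2-methoxyphenol | COc1cc(ccc1O)[C@@H]1OC[C@@H]2[C@H]1CO[C@H]2c1cc(OC)c(OCC=C)c(OC)c1 | intermediate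
19 | (R)-4-benzyloxazolidin-2-one | O=C1N[C@H](Cc2ccccc2)CO1 | starting material
20 | N-lithio-(R)-4-benzyloxazolidin-2-one | [Li]N1[C@H](Cc2ccccc2)COC1=O | intermediate
21 | (R)-4-benzyl-3-(bromoacetyl)oxazolidin-2-one | O=C(CBr)N1[C@H](Cc2ccccc2)COC1=O | intermediate
22 | (R)-4-benzyl-3-[2-(4-{(1R,3aS,4R,6aS)-4-[4-(allyloxy)-3,5-dimethoxyphenyl]tetrahydro-1H,3H-furo[3,4-c]furan-1-yl}-2-methoxyphenoxy)acetyl]oxazolidin-2-one | COc1cc(ccc1OCC(=O)N1[C@H](Cc2ccccc2)COC1=O)[C@@H]1OC[C@@H]2[C@H]1CO[C@H]2c1cc(OC)c(OCC=C)c(OC)c1 | intermediate
23 | 4-(allyloxy)-3-methoxybenzaldehyde | COc1cc(C=O)ccc1OCC=C | intermediate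
24 | (Z)-dibutylboron enolate of 22 | CCCCB(CCCC)O/C(N1[C@H](Cc2ccccc2)COC1=O)=C\Oc1ccc(cc1OC)[C@@H]1OC[C@@H]2[C@H]1CO[C@H]2c1cc(OC)c(OCC=C)c(OC)c1 | intermediate
25 | (R)-4-benzyl-3-[(2R,3S)-3-[4-(allyloxy)-3-methoxyphenyl]-3-hydroxy-2-(4-{(1R,3aS,4R,6aS)-4-[4-(allyloxy)-3,5-dimethoxyphenyl]tetrahydro-1H,3H-furo[3,4-c]furan-1-yl}-2-methoxyphenoxy)propanoyl]oxazolidin-2-one | COc1cc([C@H](O)[C@H](C(=O)N2[C@H](Cc3ccccc3)COC2=O)Oc2ccc([C@@H]3OC[C@@H]4[C@H]3CO[C@H]4c3cc(OC)c(OCC=C)c(OC)c3)cc2OC)ccc1OCC=C | intermediate
26 | (1S,2S)-1-[4-(allyloxy)-3-methoxyphenyl]-2-(4-{(1R,3aS,4R,6aS)-4-[4-(allyloxy)-3,5-dimethoxyphenyl]tetrahydro-1H,3H-furo[3,4-c]furan-1-yl}-2-methoxyphenoxy)propane-1,3-diol | COc1cc([C@H](O)[C@H](CO)Oc2ccc([C@@H]3OC[C@@H]4[C@H]3CO[C@H]4c3cc(OC)c(OCC=C)c(OC)c3)cc2OC)ccc1OCC=C | intermediate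
27 | (1S,2S)-1-(4-hydroxy-3-methoxyphenyl)-2-(4-{(1R,3aS,4R,6aS)-4-(4-hydroxy-3,5-dimethoxyphenyl)tetrahydro-1H,3H-furo[3,4-c]furan-1-yl}-2-methoxyphenoxy)propane-1,3-diol (CNP0255927.3) | COc1cc([C@H](O)[C@H](CO)Oc2ccc([C@@H]3OC[C@@H]4[C@H]3CO[C@H]4c3cc(OC)c(O)c(OC)c3)cc2OC)ccc1O | target

## Step count and least certain steps

Total: 17 steps. Longest linear sequence: 12 steps (1, 2, 6, 7, 8, 9, 10, 11, 13, 15, 16, 17).

**Step 6 (key step).**
- What may go wrong: capture of the crowded lithium enolate 11 by aldehyde 9 may be slow, so that proton quench, retro-aldol cleavage on warming or consumption of 7 by unreacted 10 takes over. Attack of n-BuLi on the allyl ether is a second risk if the metalation of 3 is run too warm.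
- Fallback: the two bond formations are separated. From 3 and 7 the conjugate addition is run alone and quenched cold to give the trans lactone (4S,5S)-4-{2-[4-(allyloxy)-3,5-dimethoxyphenyl]-1,3-dithian-2-yl}-5-(menthyloxy)dihydrofuran-2(3H)-one F1, which is purified. F1 is then deprotonated with LDA in THF at −78 °C, which regenerates enolate 11 free of other bases, and 9 is added to return to 12. Each C–C bond can then be optimised on its own.

**Step 10.**
- What may go wrong: loss of kinetic control. The acid can re-ionise the benzylic ether bonds of 17 and equilibrate C7 and C7' towards endo epimers, which are not much less stable. The C7 hydroxyl may also capture the C7' cation in place of the C9 hydroxyl, giving a 2,5-diaryltetrahydrofuran.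
- Fallback: the two rings are closed in separate operations, starting from 13. CSA (cat.) in CH2Cl2 at 0 °C ionises only C7', because C7 is still a dithiane, and closes the first ring to [(2R,3S,4S)-4-{2-[4-(allyloxy)-3,5-dimethoxyphenyl]-1,3-dithian-2-yl}-2-[4-(tert-butyldimethylsilyloxy)-3-methoxyphenyl]oxolan-3-yl]methanol F2. PhI(OCOCF3)2 in wet MeCN unmasks the ketone [4-(allyloxy)-3,5-dimethoxyphenyl][(3S,4S,5R)-5-[4-(tert-butyldimethylsilyloxy)-3-methoxyphenyl]-4-(hydroxymethyl)oxolan-3-yl]methanone F3. NaBH4 gives 16, in which a single cation with a single hydroxyl partner remains, and brief acid treatment closes it to 17.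

**Step 8.**
- What may go wrong: the trivalent iodine reagent may oxidise the electron-rich rings, and the unmasked β-hydroxy ketone may enolise at C8 (epimerisation) or lose water.
- Fallback: the order of unmasking and reduction is reversed. From 12, PhI(OCOCF3)2 in wet MeCN gives the keto lactone (3R,4S,5S)-4-[4-(allyloxy)-3,5-dimethoxybenzoyl]-3-{(R)-[4-(tert-butyldimethylsilyloxy)-3-methoxyphenyl](hydroxy)methyl}-5-(menthyloxy)dihydrofuran-2(3H)-one F4, which has only one free hydroxyl. F4 is added at once to LiAlH4 in THF at −78 → 0 °C, which reduces ketone, lactone and acetal together and returns to 15 with one step fewer.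

**Step 13.**
- What may go wrong: acyl transfer. Phenoxide or carbonate may attack the exocyclic imide carbonyl of 21 or 22 and cleave the auxiliary instead of displacing bromide.
- Fallback: the ether is made first and the auxiliary attached afterwards. From 18, ethyl bromoacetate and K2CO3 in acetone give ethyl 2-(4-{(1R,3aS,4R,6aS)-4-[4-(allyloxy)-3,5-dimethoxyphenyl]tetrahydro-1H,3H-furo[3,4-c]furan-1-yl}-2-methoxyphenoxy)acetate F5. LiOH in THF/H2O gives the corresponding aryloxyacetic acid F6. Pivaloyl chloride and Et3N convert F6 into its mixed pivalic anhydride F7, which acylates the lithiated oxazolidinone 20 to return to 22.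

**Step 15.**
- What may go wrong: erosion of syn selectivity at C7''. The aryloxy oxygen organises the boron enolate less well than an alkoxy group, and the electron-rich aldehyde reacts slowly and reversibly. Some ionisation of the furofuran ethers by the boron triflate is a lesser risk.

## Further compounds

F1 | step 6 | (4S,5S)-4-{2-[4-(allyloxy)-3,5-dimethoxyphenyl]-1,3-dithian-2-yl}-5-{[(1S,2R,5S)-2-isopropyl-5-methylcyclohexyl]oxy}dihydrofuran-2(3H)-one | O=C1C[C@H](C2(SCCCS2)c2cc(OC)c(OCC=C)c(OC)c2)[C@@H](O[C@H]2C[C@@H](C)CC[C@@H]2C(C)C)O1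
F2 | step 10 | [(2R,3S,4S)-4-{2-[4-(allyloxy)-3,5-dimethoxyphenyl]-1,3-dithian-2-yl}-2-[4-(tert-butyldimethylsilyloxy)-3-methoxyphenyl]oxolan-3-yl]methanol | COc1cc(ccc1O[Si](C)(C)C(C)(C)C)[C@@H]1OC[C@@H](C2(SCCCS2)c2cc(OC)c(OCC=C)c(OC)c2)[C@H]1CO
F3 | step 10 | [4-(allyloxy)-3,5-dimethoxyphenyl][(3S,4S,5R)-5-[4-(tert-butyldimethylsilyloxy)-3-methoxyphenyl]-4-(hydroxymethyl)oxolan-3-yl]methanone | COc1cc(ccc1O[Si](C)(C)C(C)(C)C)[C@@H]1OC[C@@H](C(=O)c2cc(OC)c(OCC=C)c(OC)c2)[C@H]1CO
F4 | step 8 | (3R,4S,5S)-4-[4-(allyloxy)-3,5-dimethoxybenzoyl]-3-{(R)-[4-(tert-butyldimethylsilyloxy)-3-methoxyphenyl](hydroxy)methyl}-5-{[(1S,2R,5S)-2-isopropyl-5-methylcyclohexyl]oxy}dihydrofuran-2(3H)-one | O1[C@H](O[C@H]2C[C@@H](C)CC[C@@H]2C(C)C)[C@@H](C(=O)c2cc(OC)c(OCC=C)c(OC)c2)[C@H]([C@@H](O)c2ccc(O[Si](C)(C)C(C)(C)C)c(OC)c2)C1=O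
F5 | step 13 | ethyl 2-(4-{(1R,3aS,4R,6aS)-4-[4-(allyloxy)-3,5-dimethoxyphenyl]tetrahydro-1H,3H-furo[3,4-c]furan-1-yl}-2-methoxyphenoxy)acetate | CCOC(=O)COc1ccc(cc1OC)[C@@H]1OC[C@@H]2[C@H]1CO[C@H]2c1cc(OC)c(OCC=C)c(OC)c1
F6 | step 13 | 2-(4-{(1R,3aS,4R,6aS)-4-[4-(allyloxy)-3,5-dimethoxyphenyl]tetrahydro-1H,3H-furo[3,4-c]furan-1-yl}-2-methoxyphenoxy)acetic acid | OC(=O)COc1ccc(cc1OC)[C@@H]1OC[C@@H]2[C@H]1CO[C@H]2c1cc(OC)c(OCC=C)c(OC)c1
F7 | step 13 | mixed anhydride of F6 with pivalic acid | CC(C)(C)C(=O)OC(=O)COc1ccc(cc1OC)[C@@H]1OC[C@@H]2[C@H]1CO[C@H]2c1cc(OC)c(OCC=C)c(OC)c1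
A1 | alternative 1 | methyl (3aS,4R,6aS)-4-[4-(tert-butyldimethylsilyloxy)-3-methoxyphenyl]-1-oxotetrahydro-1H,3H-furo[3,4-c]furan-6a-carboxylate | CC(C)(C)[Si](C)(C)Oc1ccc([C@@H]2OC[C@]3(C(=O)OC)[C@H]2COC3=O)cc1OC
A2 | alternative 1 | methyl (1R,5S,6S)-6-[4-(tert-butyldimethylsilyloxy)-3-methoxyphenyl]-2-oxo-3-oxabicyclo[3.1.0]hexane-1-carboxylate | CC(C)(C)[Si](C)(C)Oc1ccc(cc1OC)[C@@H]1[C@@H]2COC(=O)[C@]12C(=O)OC
A3 | alternative 1 | formaldehyde | C=O
A4 | alternative 2 | 4-{(1R,3aS,4R,6aS)-4-[4-(benzyloxy)-3,5-dimethoxyphenyl]tetrahydro-1H,3H-furo[3,4-c]furan-1-yl}-2-methoxyphenol | COc1cc([C@@H]2OC[C@@H]3[C@H]2CO[C@H]3c2cc(OC)c(OCc4ccccc4)c(OC)c2)ccc1O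
A5 | alternative 2 | (2S,3S)-2-[4-(benzyloxy)-3,5-dimethoxybenzyl]-3-(4-hydroxy-3-methoxybenzyl)butane-1,4-diol | COc1cc(C[C@H](CO)[C@@H](CO)Cc2cc(OC)c(OCc3ccccc3)c(OC)c2)ccc1O
A6 | alternative 3 | (3R,3aS,6R,6aR)-6-[4-(benzyloxy)-3,5-dimethoxyphenyl]-3-[4-(tert-butyldimethylsilyloxy)-3-methoxyphenyl]tetrahydro-1H,3H-furo[3,4-c]furan-1-one | CC(C)(C)[Si](C)(C)Oc1ccc([C@@H]2OC(=O)[C@@H]3[C@H]2CO[C@H]3c2cc(OC)c(OCc4ccccc4)c(OC)c2)cc1OC
A7 | alternative 3 | (4S,5R)-4-({[4-(benzyloxy)-3,5-dimethoxybenzyl]oxy}methyl)-3-diazo-5-[4-(tert-butyldimethylsilyloxy)-3-methoxyphenyl]dihydrofuran-2(3H)-one | CC(C)(C)[Si](C)(C)Oc1ccc([C@@H]2OC(=O)C(=[N+]=[N-])[C@H]2COCc2cc(OC)c(OCc3ccccc3)c(OC)c2)cc1OC
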